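Blue, with 0.348 M of solid reagent and half of red's substrate, reads 4.2% left-handed product at 50.0 min, and red, with 0.49 M, reads 4.5% at the same time.

| flask | left-handed substrate | right-handed substrate | solid reagent | temperature | remark | time |
|---|---|---|---|---|---|---|
| red | 0.29 M | 0.29 M | 0.49 M | −5 °C | run made earlier |  |
| teal | 0.29 M | 0.29 M | 0.77 M | 30 °C | run made earlier |  |
| blue | 0.14 M | 0.14 M | 0.348 M | −5 °C | run made earlier |  |
| oak | 0.29 M | 0.29 M | 0.348 M | 60 °C |  | 2.0 min |
| larch | 0.29 M | 0.29 M | 0.348 M | 30 °C |  | 2.0 min |
| birch | 0.29 M | 0.29 M | 0.348 M | 0 °C |  | 2.0 min |

| run | time / min | left-handed product / % |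
|---|---|---|
| red | 6.00 | 0.4 |
| red | 12.0 | 0.9 |
| red | 20.0 | 1.8 |
| red | 25.0 | 2.0 |
| red | 30.0 | 2.4 |
| red | 40.0 | 2.9 |
| red | 50.0 | 4.5 |
| teal | 0.667 | 1.9 |
| teal | 1.00 | 2.1 |
| teal | 1.33 | 2.6 |
| teal | 2.00 | 3.8 |
| teal | 4.00 | 7.7 |
| teal | 6.00 | 11.0 |
| teal | 8.00 | 14.9 |
| blue | 4.00 | 0.5 |
| blue | 8.00 | 0.5 |
| blue | 12.0 | 1.1 |
| blue | 25.0 | 1.5 |
| blue | 50.0 | 4.2 |

(each reading ± 0.3 percentage points)
- the flask that comes out highest in amount of left-handed product, in percent of the left-handed substrate and right-handed substrate together charged, or "all alike" when all lie within 1.5 percentage points (oak / larch / birch / all alike)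
- left-handed product at the end, in percent of the left-handed substrate and right-handed substrate together charged, oak
- left-handed product at the end, in percent of the left-handed substrate and right-handed substrate together charged, larch
- left-handed product at the end, in percent of the left-handed substrate and right-handed substrate together charged, birch
- partner is single-handed; left-handed substrate and right-handed substrate are mirror images of each other, charged as a racemate, each of them at the stated concentration
- solid reagent is a solid; its amount is given per volume of the solution
- the analysis behind the earlier runs scatters by 0.3 percentage points, standard deviation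
- at the start none of the solid reagent is in solution
- the handed part of partner does not stay in what it makes, so the products of the two hands are mirror images too

Two chemists at the board read those runs differently.

The first says that the solution stays saturated, so [partner] holds and left-handed substrate falls pseudo-first-order, with product = 50%·(1 − e^(−kt)). My stand-in for this view takes k from teal's last reading, 0.0442 min⁻¹, and doubles it for every 10 degrees. That is 3 doublings up to 60 °C, so k = 0.354 min⁻¹ and oak reaches 25.4% in 2.0 min. The forecast, on its own fit, says oak comes highest, with oak 26% (14% to 33%), larch 4.2% and birch 0.26%, reasoning “zero order in solid, as expected for a saturated solution”. Its oak number stands close to that doubling figure from teal.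

The second says that the solid is a stock. She defines the store time, the minutes the charged solid lasts if drawn at the opening rate of left-handed product, 3.39 min in oak. Teal's store time is 60.0 min against 8.00 min of readings, while oak's is close to its 2.0 min, so teal's readings span a smaller share of its store than oak's time does of oak's. If strength sinks steadily with the stock, its mean over oak is 0.705, and her reckoning, not the forecast's, gives 19.6%.

Oak gives 12.4%, larch 3.77% and birch 0.265%, so oak comes highest, but the second chemist stood nearer in oak. The first keeps birch, with 18.0% of its solid still there at 2.00 min. At 0.120 min in oak, self-condensation uses partner 3.6 times as fast as the left-handed step, and by 2.00 min the ratio is 0.98.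

    2 partner → self-condensation product (k = 0.0810 M⁻¹ s⁻¹, Ea = 73.0 kJ mol⁻¹)
    solid reagent ⇌ partner, rate k2*(cs2 - [partner]) while solid is left; crystals form when [partner] > cs2 (solubility = 0.280 M, k = 0.130 s⁻¹)
    partner + left-handed substrate → left-handed product (k = 0.0250 M⁻¹ s⁻¹, Ea = 63.0 kJ mol⁻¹)
    partner + right-handed substrate → right-handed product (k = 0.00180 M⁻¹ s⁻¹, Ea = 60.0 kJ mol⁻¹)
    (constants at 60 °C)

Drawn by both steps at the opening ratio, oak's store time shrinks to 0.745 min, and full strength for that long gives 11.6%, against 12.4%. The neighbour with 0.087 M of solid, with oak's ratio taken over, has a store time of 0.186 min, which gives 3.19%; computed, it reaches 5.47%.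

The numbers in the tables are simulated for substances that don't exist; scatter was added.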